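(The data are calculated from invented constants; the scatter is artificial.)

Start from the constants. None is given, so you read the one you need from the readings.

| setting | Tuesday's | Sunday's | flask |
|---|---|---|---|
| left-handed substrate | 0.10 M | 0.10 M | 0.10 M |
| right-handed substrate | 0.10 M | 0.10 M | 0.10 M |
| solid reagent | 0.20 M | 0.40 M | 0.200 M |
| remark | the very flask that is asked about, followed so far | run made earlier |  |
| time |  |  | 12 h |

- Tuesday's (time / min: right-handed substrate / %, left-handed substrate / %): 20.0: 50.4, 50.1; 40.0: 50.5, 48.9; 60.0: 50.4, 48.7; 80.0: 50.2, 48.0; 90.0: 49.6, 47.7; 120: 50.1, 46.5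
- Sunday's (time / h: right-handed substrate / %, left-handed substrate / %): 0.667: 50.6, 50.1; 1.00: 49.2, 49.0; 1.50: 49.6, 48.2; 2.50: 50.6, 45.9; 4.00: 49.5, 41.4; 6.00: 50.5, 36.7; 8.00: 49.3, 31.2

(readings scatter by 0.5 percentage points)

- coupling partner is single-handed; left-handed substrate and right-handed substrate are mirror images of each other, charged as a racemate, each of them at the stated concentration
- as a solid, counted per litre of solution: solid reagent
- what was read earlier has a scatter of 0.5 percentage points, one standard deviation
- at the start none of the solid reagent is in solution
- the handed part of coupling partner does not stay in what it makes, so the products of the two hands are mirror images too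

- whether the excess of right-handed substrate over left-handed substrate among what is left of the two reaches 80% by 12 h (yes / no)
- the highest excess of right-handed substrate over left-handed substrate among what is left of the two up to 12 h

At the first instant no solid reagent is in solution. The readings then show a lag: in Sunday's run the left-handed substrate still reads 50.1% at 0.667 h. In the middle the right-handed substrate stays level within the scatter, reading 49.3% at 8.00 h, while the left-handed substrate falls. I take c(coupling partner) as steady in that stretch, so the loss is pseudo-first-order. From 45.9% at 2.50 h to 31.2% at 8.00 h, Sunday's readings give the fraction of left-handed substrate lost per hour, 0.0702 h⁻¹.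

That joins the two ends if the lag is over by 2.50 h, which I assume. Tuesday's flask has half of Sunday's solid, yet at 120 min it reads 46.5%, in line with Sunday's curve. So I carry the constant over, assuming the solid lasts. At 12 h that leaves 23.6% of left-handed substrate, an excess of 36.0%, still rising at the end.

The forecast says no and 40%, holding that “the rate does not depend on how much solid is present”. My figure is lower: I let the loss slow with what is left, while the forecast keeps a straight line.

The flask gives no and 34.8%, with left-handed substrate at 23.6% at 12.0 h.

    solid reagent ⇌ coupling partner, rate k1*(cs1 - [coupling partner]) while solid is left; crystals form when [coupling partner] > cs1 (solubility = 0.0640 M, k = 1.06 × 10⁻⁴ s⁻¹)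
    left-handed product ⇌ right-handed product (k = 3.52 × 10⁻⁴ s⁻¹)
    coupling partner + right-handed substrate → right-handed product (k = 2.11 × 10⁻⁵ M⁻¹ s⁻¹)
    coupling partner + left-handed substrate → left-handed product (k = 6.62 × 10⁻⁴ M⁻¹ s⁻¹)
    coupling partner → decomposed reagent (k = 7.63 × 10⁻⁵ s⁻¹)

Divide 0.0702 h⁻¹ by the rate constant of coupling partner with left-handed substrate, 6.62 × 10⁻⁴ M⁻¹ s⁻¹. You get 0.0295 M of coupling partner, and the flask holds 0.0286 M at 6.00 h.

Now take the neighbour flask with 0.12 M of solid reagent. Carried to 12 h with its solid lasting, 0.0702 h⁻¹ gives 23.6% of left-handed substrate and an excess of 36.0%. Computed, that flask ends higher at 27.7%, with a top of 27.9% and its solid reagent at 0%.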